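(The runs were computed from invented constants.)

At early times the two products already stand close to their last ratio: Thursday's run reads 73.0% at 0.200 min and 71.6% at 2.50 min for the target share, c(target)/(c(target) + c(isomer)). That is the first rung of the ladder, so the share can be frozen and the sum of the pair remains to be found. The solid comes next: at the concentration of this flask, Thursday's run reads 0% solid substrate at 1.00 min, and its side product then stays near 2.8%. The partner's tail comes last: Sunday's run, with 0.90 equiv, still gains target between 1.50 min and 2.50 min, and its pair reads 75.0% at the later time.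

| flask | solid substrate | partner | remark | time |
|---|---|---|---|---|
| Sunday's | 0.035 M | 0.90 equiv | run made earlier |  |
| Wednesday's | 0.14 M | 0.90 equiv | run made earlier |  |
| Thursday's | 0.071 M | 1.8 equiv | run made earlier |  |
| flask | 0.071 M | 0.900 equiv |  | 4.0 min |

| run | time / min | side product / % | isomer of the product / % | target / % | solid substrate / % |
|---|---|---|---|---|---|
| Sunday's | 0.200 | 0.2 | 2.2 | 6.6 | 37.6 |
| Sunday's | 0.667 | 0.5 | 11.1 | 29.2 | 0.2 |
| Sunday's | 1.00 | 0 | 15.3 | 38.3 | 0.4 |
| Sunday's | 1.50 | 0.1 | 18.0 | 45.5 | 0 |
| Sunday's | 2.50 | 0.3 | 21.5 | 53.5 | 0 |
| Wednesday's | 0.200 | 0.7 | 1.1 | 4.7 | 83.4 |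
| Wednesday's | 0.333 | 1.5 | 3.3 | 9.6 | 73.3 |
| Wednesday's | 0.667 | 5.1 | 8.1 | 22.0 | 50.9 |
| Wednesday's | 1.33 | 12.6 | 16.1 | 39.8 | 13.3 |
| Wednesday's | 2.50 | 13.0 | 21.5 | 54.1 | 0 |
| Thursday's | 0.200 | 0.3 | 3.7 | 10.0 | 67.3 |
| Thursday's | 0.667 | 3.1 | 17.2 | 45.8 | 6.9 |
| Thursday's | 1.00 | 3.0 | 24.5 | 61.2 | 0 |
| Thursday's | 1.50 | 2.9 | 26.8 | 67.4 | 0 |
| Thursday's | 2.50 | 2.8 | 27.4 | 69.2 | 0.2 |

(scatter of a reading: 0.3 percentage points)

- in percentages every species weighs as the solid substrate in it: one side product counts as two
- as a solid, counted per litre of solution: solid substrate
- at the start none of the solid substrate is in solution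
- as a choice and as an amount asked, solid substrate means what is still solid

- where most of what was charged as solid substrate, at 4.0 min is found (target / solid substrate / side product / isomer of the product)
- the largest share itself, whichever of these holds it, in percent of the solid substrate charged

Partner is the limiting reagent here: taking one partner for each product, the flask's pair stays within its charge of 0.900 equiv, which, with the share frozen, puts target under a ceiling of 64.4%, the share times the charge. The reckoning here commits to target as the largest, because the share exceeds 0.5, and places it between Sunday's last 53.5% and that ceiling. The forecast gives target at 60.5%, a single value inside that range, reasoning that “Total products are about 85%”.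

The flask gives target at 60.3%, with 24.1% of the isomer.

    solid substrate ⇌ dissolved substrate, rate k1*(cs1 - [dissolved substrate]) while solid is left; crystals form when [dissolved substrate] > cs1 (solubility = 48.0 mM, k = 0.0483 /s)
    dissolved substrate + partner → target (k = 0.776 /M/s)
    solid substrate + target → side product (k = 0.0711 /M/s)
    target ⇌ isomer of the product (K = 0.400, k = 0.230 /s)

In this flask the step between target and isomer has, by that step alone and both ways together, a relaxation half-life of 0.861 s, far shorter than the 4.0 min of the run, and the frozen share times the flask's pair gives 60.5% of target. A changed partner charge would part this flask from the forecast's share, for target moves by 5 points at 0.807 equiv or at 1.03 equiv; the neighbour flask with 0.540 equiv has a ceiling of 38.7% by the same share, and it holds 37.6% of target, less than that ceiling, with 0.27% of its partner left.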